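## Structural features

The target is a furanoheliangolide. A ten-membered carbocycle (C1–C10) is spanned by an oxygen bridge from C3 to C10, so that O, C10, C1 (ketone), C2 and C3 form a 3(2H)-furanone, and an α-methylene-γ-butyrolactone (C6–O–C12(=O)–C11(=C13)–C7) is trans-fused across C6–C7. The furanone enone is conjugated with the (4Z)-C4=C5 olefin (C15 methyl on C4), which the bridged ring can hold only in the cis geometry. Five stereocentres follow one another: C6 (R), C7 (S), C8 (S), C9 (R) and the quaternary C10 (R; C14 methyl, ring oxygen, C1 carbonyl). O6 and O8 are 1,3-anti and the O8/O9 pair is threo, which is the arrangement of L-tartaric acid. C8 and C9 carry two different esters (isovalerate and acetate) on neighbouring secondary oxygens. The fragile groups are the α-methylene lactone (a Michael acceptor), the vinylogous-ester dienone, the allylic C6–O bond and the two esters, which can migrate or hydrolyse. The real difficulty lies in closing a strained, bridged medium ring around a trisubstituted olefin, building the quaternary C10 beside C9, telling O8 from O9, and attaching the C11 branch to C7 trans to O6. The key step exploits the fact that C7, without C11, is an ordinary ring methylene whose hydrogens are 1,5-related to a carbene carbon tethered through an acyl group to O6, so the lactone ring (C6, O, C12, C11, C7) closes by forming C7–C11 directly.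

## Logic of the disconnections

**27 → 26.** The exocyclic C11=C13 bond is cut first. The α-methylene lactone is the most reactive group of 27 and should meet neither acid, nucleophiles nor acylating agents, so it is made last. What remains is 26, whose phosphonate is both the olefination handle and the second acceptor group needed by the carbene step before it. The forward olefination must work with formaldehyde and a mild carbonate base, because two ordinary esters are present.

**26 → 25.** The C7–C11 bond is cut, which opens the γ-lactone to an O6 diazo(phosphono)acetate. C7 becomes a plain methylene, so the carbocycle can be assembled without a carbon branch or a stereocentre at C7. The gain is one ring, one C–C bond and the C6/C7 relative configuration. The forward step must replace the one C7 hydrogen that is trans to O6, in preference to C8–H and to addition across C4=C5. For that reason O8 and O9 of 25 already carry the final acyl groups and not an acetal, whose ether oxygen would activate C8–H (this hydrogen is cis to O6 on the ring).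

**25 → 21 (through 24, 23, 22).** The C11 diazo group and the O9 and O8 acyl bonds are removed, and the two oxygens are tied back into one isopropylidene acetal. Esters cannot survive the organometallic steps that build the ring system; the acetal comes with the chiral pool and hides both oxygens in one group. The demand is that O8 be acylated before O9 in 22, which relies on C9–OH being flanked by the fully substituted C10.

**21 → 20.** The C4=C5 double bond is cut (ring-closing metathesis). It is the only C=C of the carbocycle outside the furanone, both halves end in simple 1-alkenes, and the ring dictates the Z geometry. The ten-membered ring is opened to a chain hung on a preformed furanone. The forward step asks a ruthenium carbene to engage a 1,1-disubstituted, conjugated olefin at high dilution; the trans-dioxolane and the planar furanone are counted on to hold the ends together.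

**20 → 18 + 19, and 18 → 17.** The O6–C12 ester bond is cut to separate the two-carbon phosphonoacetyl unit, and O6 is returned to a silyl ether. The acyl group is therefore introduced only after the last strongly basic step. The only demand is a fluoride deprotection that spares the dienone.

**17 → 15 → 14.** The O–C3 bond of the furanone is cut and the C1 carbonyl is traced back to an alkyne carbon: the heterocycle is the cyclization product of a 4-hydroxy-2-ynone, itself the oxidation product of the C3 carbinol. An alkyne flanked by two carbinols is available by two acetylide additions. The forward steps need an oxidant that touches only the activated C3 alcohol, and an amine-triggered hydration and cyclization in which the C10 hydroxyl closes on C3.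

**14 → 13.** The C10–C14 (methyl) bond is cut. A C10 ketone that bears the alkynyl group and sits next to O9 can chelate magnesium, and methyl attack on that chelate gives the required C10 configuration; adding the alkynyl group to a methyl ketone under the same model would give the epimer. The quaternary stereocentre is removed. The forward step demands clean 1,2-addition to an ynone under chelation control.

**13 → 9 + 12, and 12 → 10 + 11.** The C10–C1 bond is cut, dividing the molecule into a C6–C10 acyl donor and a C1–C4 alkyne (with C15 and the extra olefin carbon). The alkyne is cut at C2–C3 into two commercial pieces. This is the convergent point of the route. 12 may be racemic because C3 ends as a carbonyl. The forward acylation must stop at the ketone, hence the N-methoxy-N-methylamide in 9.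

**9 → 6 (through 8, 7).** After functional-group changes (amide from ester, silyl ether from alcohol), the C5–C6 bond is cut: the vinyl group is removed from the C6 carbinol. This takes away the C6 stereocentre and leaves an aldehyde. The forward addition must be face-selective by reagent control; the 1,3-anti outcome wanted is also the one a chelated β-alkoxy aldehyde prefers.

**6 → 1 (through 4, 3, 2).** C6 is traced to the inner carbon of a terminal olefin, the C6–C7 bond is cut (vinyl nucleophile on a C7 electrophile), and the C7 leaving group is traced to a primary alcohol and then to one of the two ester groups of 1. Compound 1 holds C8 and C9 in the correct absolute configuration and C7 and C10 as its two equivalent ester carbons, so no stereocentre of the diol has to be made. The demands are reduction of only one ester of 1, and substitution at a primary carbon β to oxygen without attack on the remaining ester.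

## Other disconnections considered

**Alternative 1:** The cut is the C1–C10 bond; the ten-membered ring is traced back to a carvone-derived six-membered ring (C3–C8 bond intact) carrying an alkynyl and an alkenyl arm.
- **Forward key step:** An anionic oxy-Cope [3,3] shift of the C3 potassium alkoxide joins the ynol-ether carbon C1 to C10 and breaks C3–C8, giving the ten-membered 1-ethoxy enone A1 with a trans C8=C9 olefin.
- **In its favour:** Carvone supplies C4/C15, C7 with its three-carbon branch (C11–C13) and the absolute configuration at C7. The ring is formed by a unimolecular pericyclic step that needs no high dilution. The cis C4=C5 bond is inherited from the cyclohexene.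
- **Against it here:** C10 is set only through the chair/boat preference of the transition state and the geometry of a tetrasubstituted enol ether. O8 and O9 must later be added to a trans-cyclodecene from the correct face of a flexible ring. Three acetal protecting groups must be removed before furanone and lactone closure.
- **Comparison:** On structure, it is better at C7 (no functionalization of an unactivated C–H) and equal on the olefin geometry, but weaker at C8–C10, which the chosen plan takes from tartrate and a chelate. On mechanism, its ring formation is the more dependable of the two. On step economy no clear advantage is expected either way.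

**Alternative 2:** The cut is the C1=C6 bond of a fused bicyclic precursor, whose perimeter is the ten-membered ring.
- **Forward key step:** Ozonolysis of the tetrasubstituted C1=C6 olefin unveils ketones at C1 and C6 beside the existing C3 ketone, and the C10 hydroxyl condenses with C3 (O–C3 bond) to give the furanone-bridged keto acid A2.
- **In its favour:** There is no medium-ring cyclization at all, which is better than any macrocyclization including the metathesis used here. C7–C10 are set on a rigid fused bicycle, and the C7 carboxymethyl branch is present from the start, again better than a late C–H insertion.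
- **Against it here:** The anisole starting point is achiral, so absolute configuration needs a separate asymmetric step. A2 still lacks the C4=C5 olefin (dehydrogenation next to the C6 ketone) and the 6R alcohol (ketone reduction), and the lactone must be α-methylenated through enolate chemistry on a base-sensitive molecule.
- **Comparison:** On structure and ring formation it is the safer plan. On mechanism it moves the risk to late oxidation-state adjustments at C4–C6 and C11. On step economy it is expected to be longer than the chosen plan.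

**Alternative 3:** The cut is the C9–C10 bond.
- **Forward key step:** A tethered 3-silyloxy-2-methylfuran adds through its methyl-bearing carbon (C10) to the C9 aldehyde. This regenerates the furanone and closes the carbocycle, giving A3 with the α-methylene lactone already in place.
- **In its favour:** It is the most convergent plan: one step forms the ring, the furanone, C9 and C10. In A3, O8 (ether) and O9 (free hydroxyl) are already differentiated, so the two acylations are unambiguous; this is better than the steric differentiation used here. Few steps follow the ring closure.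
- **Against it here:** Two stereocentres, one quaternary, are created during an entropically demanding ten-membered closure with no obvious control element for either face. The α-methylene lactone must survive the Lewis acid or fluoride used, and the Z C4=C5 bond must be built in the open chain.
- **Comparison:** On structure and step economy it is the better plan. On mechanism it carries the largest stereochemical risk at C9/C10, where the chosen plan uses the chiral pool and a chelate-controlled addition. Both plans share a demanding ring closure and are equal on that point.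

Key step: step 20

**Remarks before the steps**

- Assumption: atoms are numbered as in germacranolides (C1 ketone, C3–O–C10 bridge, C4=C5, C6 lactone oxygen, C7 lactone carbon, C11–C13 lactone carbons, C14 on C10, C15 on C4), and the target is read as (4Z,6R,7S,8S,9R,10R).
- Remark: the CIP descriptors at C6 and C10 change along the route through priority changes only; the spatial arrangement is constant.
- Remark: the insertion creates two stereocentres, C7 and C11; only C7 persists.
- Remark: 1 is the catalogue acetonide of dimethyl L-tartrate.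

## Route

Step 1
Reactants: 1 dimethyl (4R,5R)-2,2-dimethyl-1,3-dioxolane-4,5-dicarboxylate
Product: 2 methyl (4R,5S)-5-(hydroxymethyl)-2,2-dimethyl-1,3-dioxolane-4-carboxylate
Conditions: NaBH4 (0.6 equiv), MeOH, −10 → 0 °C; unreacted 1 recycled
Reagents that add atoms: none
Why: Borohydride reduction of an activated α-alkoxy ester; the two esters of C2-symmetric 1 are equivalent, so reduction of either gives the same hydroxy ester, and the reaction is stopped short of full conversion. The ring CH carbons (C8, C9) are not touched.

Step 2
Reactants: 2 methyl (4R,5S)-5-(hydroxymethyl)-2,2-dimethyl-1,3-dioxolane-4-carboxylate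
Product: 3 methyl (4R,5S)-2,2-dimethyl-5-{[(trifluoromethanesulfonyl)oxy]methyl}-1,3-dioxolane-4-carboxylate
Conditions: Tf2O, pyridine, CH2Cl2, −20 °C; used crude at once
Reagents that add atoms: trifluoromethanesulfonic anhydride, O=S(=O)(OS(=O)(=O)C(F)(F)F)C(F)(F)F
Why: Sulfonylation of a primary alcohol; the triflate is chosen because C7 is β to oxygen and neopentyl-like, where tosylates and iodides substitute sluggishly.

Step 3
Reactants: 3 methyl (4R,5S)-2,2-dimethyl-5-{[(trifluoromethanesulfonyl)oxy]methyl}-1,3-dioxolane-4-carboxylate
Product: 4 methyl (4R,5S)-2,2-dimethyl-5-(prop-2-en-1-yl)-1,3-dioxolane-4-carboxylate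
Conditions: CH2=CHMgBr, CuBr·SMe2 (10 mol%), THF, −78 → −30 °C
Reagents that add atoms: vinylmagnesium bromide, C=C[Mg]Br
Why: Copper-catalysed SN2 coupling of a primary alkyl triflate with a Grignard reagent; at low temperature the organocopper species should substitute at C7 faster than the Grignard reagent adds to the ester. No stereocentre is involved.

Step 4
Reactants: 4 methyl (4R,5S)-2,2-dimethyl-5-(prop-2-en-1-yl)-1,3-dioxolane-4-carboxylate
Product: 6 methyl (4R,5S)-2,2-dimethyl-5-(2-oxoethyl)-1,3-dioxolane-4-carboxylate, via secondary ozonide 5 (not isolated)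
Conditions: O3, CH2Cl2, −78 °C; then PPh3, −78 °C → rt; used without chromatography
Reagents that add atoms: ozone, [O-][O+]=O
Why: Ozonolysis with reductive work-up; the inner olefin carbon becomes the C6 aldehyde, so steps 2–4 amount to a one-carbon homologation at C7. The β-alkoxy aldehyde is carried on crude to avoid β-elimination on silica.

Step 5
Reactants: 6 methyl (4R,5S)-2,2-dimethyl-5-(2-oxoethyl)-1,3-dioxolane-4-carboxylate
Product: 7 methyl (4R,5S)-5-[(2S)-2-hydroxybut-3-en-1-yl]-2,2-dimethyl-1,3-dioxolane-4-carboxylate
Conditions: Zn(CH=CH2)2 (from CH2=CHMgBr and ZnCl2), (+)-3-exo-morpholinoisoborneol (10 mol%; the antipode that delivers the 6S carbinol), toluene, −20 → 0 °C; NH4Cl aq.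
Reagents that add atoms: divinylzinc, C=C[Zn]C=C
Why: Amino-alcohol-catalysed enantioselective addition of a diorganozinc to an aldehyde; the ligand antipode is chosen for the 6S face, which is also the 1,3-anti sense favoured by a chelated β-alkoxy aldehyde (matched case), to be confirmed by Mosher ester analysis. Zinc reagents leave the ester alone; 7 is silylated at once because a δ-hydroxy ester can lactonize.

Step 6
Reactants: 7 methyl (4R,5S)-5-[(2S)-2-hydroxybut-3-en-1-yl]-2,2-dimethyl-1,3-dioxolane-4-carboxylate
Product: 8 methyl (4R,5S)-5-[(2S)-2-(tert-butyldimethylsilyloxy)but-3-en-1-yl]-2,2-dimethyl-1,3-dioxolane-4-carboxylate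
Conditions: TBSCl, imidazole, DMF, 0 °C → rt
Reagents that add atoms: tert-butyldimethylsilyl chloride, CC(C)(C)[Si](C)(C)Cl
Why: Standard silylation of a secondary alcohol; the silyl ether must carry O6 through the organolithium, Grignard and oxidation steps.

Step 7
Reactants: 8 methyl (4R,5S)-5-[(2S)-2-(tert-butyldimethylsilyloxy)but-3-en-1-yl]-2,2-dimethyl-1,3-dioxolane-4-carboxylate
Product: 9 (4R,5S)-5-[(2S)-2-(tert-butyldimethylsilyloxy)but-3-en-1-yl]-N-methoxy-N,2,2-trimethyl-1,3-dioxolane-4-carboxamide
Conditions: MeNH(OMe)·HCl, iPrMgCl, THF, −20 → 0 °C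
Reagents that add atoms: N,O-dimethylhydroxylamine hydrochloride, CNOC.Cl
Why: Direct aminolysis of the ester by the magnesium amide to the Weinreb amide, which lets the next acetylide addition stop at the ketone. The trans-dioxolane is the more stable epimer, so C9 is not at risk.

Step 8
Reactants: 10 methacrolein; 11 ethynylmagnesium bromide
Product: 12 (±)-2-methylpent-1-en-4-yn-3-ol
Conditions: THF, −78 → 0 °C; NH4Cl aq.
Reagents that add atoms: none
Why: 1,2-Addition of an alkynyl Grignard reagent to an enal; the racemate suffices because C3 is oxidized to a ketone in step 11.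

Step 9
Reactants: 9 (4R,5S)-5-[(2S)-2-(tert-butyldimethylsilyloxy)but-3-en-1-yl]-N-methoxy-N,2,2-trimethyl-1,3-dioxolane-4-carboxamide; 12 (±)-2-methylpent-1-en-4-yn-3-ol
Product: 13 1-[(4R,5S)-5-[(2S)-2-(tert-butyldimethylsilyloxy)but-3-en-1-yl]-2,2-dimethyl-1,3-dioxolan-4-yl]-4-hydroxy-5-methylhex-5-en-2-yn-1-one (both C3 epimers)
Conditions: 12 (2.5 equiv), n-BuLi (5 equiv), THF, −78 °C; then 9, −78 → −30 °C; NH4Cl aq.
Reagents that add atoms: none
Why: Acylation of a lithium acetylide (the O,C-dilithio derivative of 12) by a Weinreb amide; the chelated tetrahedral intermediate collapses to the ynone only on work-up, so a single addition is expected and C9 is not enolized.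

Step 10
Reactants: 13 1-[(4R,5S)-5-[(2S)-2-(tert-butyldimethylsilyloxy)but-3-en-1-yl]-2,2-dimethyl-1,3-dioxolan-4-yl]-4-hydroxy-5-methylhex-5-en-2-yn-1-one
Product: 14 (2S)-2-[(4R,5S)-5-[(2S)-2-(tert-butyldimethylsilyloxy)but-3-en-1-yl]-2,2-dimethyl-1,3-dioxolan-4-yl]-6-methylhept-6-en-3-yne-2,5-diol (C10 tertiary alcohol; both C3 epimers)
Conditions: MeMgBr (3.5 equiv, Et2O), CH2Cl2, −78 °C; NH4Cl aq.
Reagents that add atoms: methylmagnesium bromide, C[Mg]Br
Why: Cram-chelate addition of a Grignard reagent to an α-alkoxy ketone: magnesium bridges the C10 carbonyl and O9, and methyl should add to the face anti to C8, which gives the C10 configuration of the target (descriptor S here only because the alkynyl carbon ranks below C9). The hard Grignard reagent should add 1,2 to the ynone; one equivalent is spent on the C3 hydroxyl.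

Step 11
Reactants: 14 (2S)-2-[(4R,5S)-5-[(2S)-2-(tert-butyldimethylsilyloxy)but-3-en-1-yl]-2,2-dimethyl-1,3-dioxolan-4-yl]-6-methylhept-6-en-3-yne-2,5-diol
Product: 15 (6S)-6-[(4R,5S)-5-[(2S)-2-(tert-butyldimethylsilyloxy)but-3-en-1-yl]-2,2-dimethyl-1,3-dioxolan-4-yl]-6-hydroxy-2-methylhept-1-en-4-yn-3-one
Conditions: MnO2 (activated, excess), CH2Cl2, rt; filtered and used crude
Reagents that add atoms: none
Why: MnO2 oxidizes only allylic and propargylic alcohols; the doubly activated secondary C3 carbinol should give the ketone from both epimers, while the tertiary C10 hydroxyl cannot react.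

Step 12
Reactants: 15 (6S)-6-[(4R,5S)-5-[(2S)-2-(tert-butyldimethylsilyloxy)but-3-en-1-yl]-2,2-dimethyl-1,3-dioxolan-4-yl]-6-hydroxy-2-methylhept-1-en-4-yn-3-one
Product: 17 (2R)-2-[(4R,5S)-5-[(2S)-2-(tert-butyldimethylsilyloxy)but-3-en-1-yl]-2,2-dimethyl-1,3-dioxolan-4-yl]-2-methyl-5-(prop-1-en-2-yl)furan-3(2H)-one, via enaminone 16 (not isolated)
Conditions: Et2NH (1.5 equiv), EtOH, 0 °C → rt; then AcOH–H2O, rt
Reagents that add atoms: water, O
Why: Known conversion of 4-hydroxy-2-ynones into 3(2H)-furanones: the amine adds to the ynone at C1, the C10 hydroxyl closes on the C3 carbonyl (5-exo-trig), and loss of water with hydrolysis of the iminium leaves the ketone at C1. The ynone is far more electrophilic than the α-methyl enone, and no bond to C10 is broken.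

Step 13
Reactants: 17 (2R)-2-[(4R,5S)-5-[(2S)-2-(tert-butyldimethylsilyloxy)but-3-en-1-yl]-2,2-dimethyl-1,3-dioxolan-4-yl]-2-methyl-5-(prop-1-en-2-yl)furan-3(2H)-one
Product: 18 (2R)-2-[(4R,5S)-5-[(2S)-2-hydroxybut-3-en-1-yl]-2,2-dimethyl-1,3-dioxolan-4-yl]-2-methyl-5-(prop-1-en-2-yl)furan-3(2H)-one
Conditions: HF·pyridine, pyridine, THF, 0 °C → rt
Reagents that add atoms: none
Why: Buffered fluoride cleavage of a secondary silyl ether; the non-basic medium spares the acetal and the base-sensitive dienone.

Step 14
Reactants: 18 (2R)-2-[(4R,5S)-5-[(2S)-2-hydroxybut-3-en-1-yl]-2,2-dimethyl-1,3-dioxolan-4-yl]-2-methyl-5-(prop-1-en-2-yl)furan-3(2H)-one; 19 2-(diethoxyphosphoryl)acetic acid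
Product: 20 (2S)-1-[(4S,5R)-2,2-dimethyl-5-[(2R)-2-methyl-3-oxo-5-(prop-1-en-2-yl)-2,3-dihydrofuran-2-yl]-1,3-dioxolan-4-yl]but-3-en-2-yl 2-(diethoxyphosphoryl)acetate
Conditions: DCC, DMAP (cat.), CH2Cl2, 0 °C → rt
Reagents that add atoms: none
Why: Steglich esterification of a secondary allylic alcohol; it proceeds with retention at C6 and introduces the acidic methylene only after the last strongly basic step.

Step 15
Reactants: 20 (2S)-1-[(4S,5R)-2,2-dimethyl-5-[(2R)-2-methyl-3-oxo-5-(prop-1-en-2-yl)-2,3-dihydrofuran-2-yl]-1,3-dioxolan-4-yl]but-3-en-2-yl 2-(diethoxyphosphoryl)acetate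
Product: 21 (4Z,6S,8S,9R,10R)-8,9-O-isopropylidene-8,9-dihydroxy-1-oxo-3,10-epoxy-11,12,13-trinorgermacra-2,4-dien-6-yl 2-(diethoxyphosphoryl)acetate
Conditions: second-generation Hoveyda–Grubbs catalyst RuCl2(H2IMes)(=CH–C6H4–2-OiPr) (15 mol%, in portions), 1,4-benzoquinone (cat.), toluene (1 mM), 90 °C
Reagents that add atoms: none
Why: Ring-closing olefin metathesis: the ruthenium carbene forms at the monosubstituted C5 olefin and closes on the 1,1-disubstituted C4 olefin with loss of ethene. The bridged ring can hold only a cis C4=C5 bond, so the Z geometry is set by the ring; the trans-dioxolane and planar furanone restrict the chain and high dilution suppresses oligomers.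

Step 16
Reactants: 21 (4Z,6S,8S,9R,10R)-8,9-O-isopropylidene-8,9-dihydroxy-1-oxo-3,10-epoxy-11,12,13-trinorgermacra-2,4-dien-6-yl 2-(diethoxyphosphoryl)acetate
Product: 22 (4Z,6S,8S,9R,10R)-8,9-dihydroxy-1-oxo-3,10-epoxy-11,12,13-trinorgermacra-2,4-dien-6-yl 2-(diethoxyphosphoryl)acetate
Conditions: CF3CO2H, H2O, CH2Cl2, 0 °C → rt
Reagents that add atoms: none
Why: Acid hydrolysis of an isopropylidene acetal that is strained by trans fusion to the ten-membered ring; the esters, furanone and phosphonate are acid-stable.

Step 17
Reactants: 22 (4Z,6S,8S,9R,10R)-8,9-dihydroxy-1-oxo-3,10-epoxy-11,12,13-trinorgermacra-2,4-dien-6-yl 2-(diethoxyphosphoryl)acetate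
Product: 23 (4Z,6S,8S,9R,10R)-6-[2-(diethoxyphosphoryl)acetoxy]-9-hydroxy-1-oxo-3,10-epoxy-11,12,13-trinorgermacra-2,4-dien-8-yl 3-methylbutanoate
Conditions: (Me2CHCH2CO)2O (1.1 equiv), 2,4,6-collidine, DMAP (5 mol%), CH2Cl2, −40 → −20 °C
Reagents that add atoms: 3-methylbutanoic anhydride, CC(C)CC(=O)OC(=O)CC(C)C
Why: Site-selective acylation: C8–OH is flanked by the C7 methylene and C9–OH by the fully substituted C10, so a limited amount of anhydride at low temperature should acylate O8 first.

Step 18
Reactants: 23 (4Z,6S,8S,9R,10R)-6-[2-(diethoxyphosphoryl)acetoxy]-9-hydroxy-1-oxo-3,10-epoxy-11,12,13-trinorgermacra-2,4-dien-8-yl 3-methylbutanoate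
Product: 24 (4Z,6S,8S,9R,10R)-9-acetoxy-6-[2-(diethoxyphosphoryl)acetoxy]-1-oxo-3,10-epoxy-11,12,13-trinorgermacra-2,4-dien-8-yl 3-methylbutanoate
Conditions: Ac2O, Et3N, DMAP, CH2Cl2, rt
Reagents that add atoms: acetic anhydride, CC(=O)OC(C)=O
Why: DMAP-catalysed acetylation of the remaining hindered secondary alcohol; with no free hydroxyl left, acyl migration is no longer possible.

Step 19
Reactants: 24 (4Z,6S,8S,9R,10R)-9-acetoxy-6-[2-(diethoxyphosphoryl)acetoxy]-1-oxo-3,10-epoxy-11,12,13-trinorgermacra-2,4-dien-8-yl 3-methylbutanoate
Product: 25 (4Z,6S,8S,9R,10R)-9-acetoxy-6-[2-diazo-2-(diethoxyphosphoryl)acetoxy]-1-oxo-3,10-epoxy-11,12,13-trinorgermacra-2,4-dien-8-yl 3-methylbutanoate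
Conditions: 4-acetamidobenzenesulfonyl azide, DBU (added last, slowly), MeCN, 0 °C → rt
Reagents that add atoms: 4-acetamidobenzenesulfonyl azide, CC(=O)Nc1ccc(cc1)S(=O)(=O)N=[N+]=[N-]
Why: Regitz diazo transfer to the active methylene of the phosphonoacetate; the base is added to a mixture already containing the azide, so that the carbanion is trapped before it can add to the dienone at C5.

Step 20
Reactants: 25 (4Z,6S,8S,9R,10R)-9-acetoxy-6-[2-diazo-2-(diethoxyphosphoryl)acetoxy]-1-oxo-3,10-epoxy-11,12,13-trinorgermacra-2,4-dien-8-yl 3-methylbutanoate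
Product: 26 (4Z,6R,7S,8S,9R,10R)-9-acetoxy-11-(diethoxyphosphoryl)-1-oxo-3,10-epoxy-13-norgermacra-2,4-dien-12,6-olid-8-yl 3-methylbutanoate (C11 epimers)
Conditions: Rh2(OAc)4 (2 mol%), ClCH2CH2Cl (5 mM, slow addition of 25), 80 °C
Reagents that add atoms: none
Why: Dirhodium tetraacetate (divalent rhodium) decomposes the diazo group with loss of N2 to an electrophilic rhodium carbenoid flanked by the ester and phosphonate acceptors. The carbenoid carbon C11 inserts into a C7–H bond through a concerted, three-centre, hydride-transfer-like transition state with retention at C7, forming C7–C11. The closest known reaction type is the rhodium-catalysed intramolecular 1,5 C–H insertion of α-diazo phosphonoacetates and diazomalonates of secondary alcohols to α-substituted γ-butyrolactones. The one ring closed is the γ-lactone O6–C12–C11–C7–C6, formed in the 1,5-insertion mode; 1,6-insertion at C8–H would give a δ-lactone and insertion at C6–H a β-lactone. The new C7 stereocentre is set by which diastereotopic hydrogen is replaced: with the C5–C6–C7–C8 chain antiperiplanar in the rigid bicycle, only the C7–H trans to O6 lies gauche to the C6–O bond and within reach of the tethered carbenoid, so insertion with retention should give the trans-fused (7S) lactone, while C11 forms as a mixture that step 21 erases. Site selectivity for C7–H over C8–H rests on the five-membered preference and on the C8 and C9 acyloxy groups, which deactivate C8–H and offer no ether oxygen for ylide formation. Chemoselectivity over cyclopropanation of the allylic C4=C5 bond rests on that olefin being trisubstituted and electron-poor through conjugation with the furanone, and on the strain of a cyclopropane fused to the bridged ring. Slow addition at high dilution in a non-aromatic solvent is meant to suppress carbene dimerization and arene addition.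

Step 21
Reactants: 26 (4Z,6R,7S,8S,9R,10R)-9-acetoxy-11-(diethoxyphosphoryl)-1-oxo-3,10-epoxy-13-norgermacra-2,4-dien-12,6-olid-8-yl 3-methylbutanoate
Product: 27 (4Z,6R,7S,8S,9R,10R)-9-acetoxy-1-oxo-3,10-epoxygermacra-2,4,11(13)-trien-12,6-olid-8-yl 3-methylbutanoate (CNP0255553.1)
Conditions: 37% aq. HCHO (excess), K2CO3, THF, 0 °C, short reaction time
Reagents that add atoms: formaldehyde, C=O
Why: Horner–Wadsworth–Emmons olefination of the α-phosphono lactone with formaldehyde; both C11 epimers converge on the exocyclic methylene. Brief exposure to carbonate at 0 °C should spare the acetate and isovalerate, and C7 is not acidic, so its configuration is kept.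

## Compound list

1 | dimethyl (4R,5R)-2,2-dimethyl-1,3-dioxolane-4,5-dicarboxylate (acetonide of dimethyl L-tartrate) | COC(=O)[C@@H]1OC(C)(C)O[C@H]1C(=O)OC | starting material
2 | methyl (4R,5S)-5-(hydroxymethyl)-2,2-dimethyl-1,3-dioxolane-4-carboxylate | COC(=O)[C@@H]1OC(C)(C)O[C@H]1CO | intermediate
3 | methyl (4R,5S)-2,2-dimethyl-5-{[(trifluoromethanesulfonyl)oxy]methyl}-1,3-dioxolane-4-carboxylate | COC(=O)[C@@H]1OC(C)(C)O[C@H]1COS(=O)(=O)C(F)(F)F | intermediate
4 | methyl (4R,5S)-2,2-dimethyl-5-(prop-2-en-1-yl)-1,3-dioxolane-4-carboxylate | COC(=O)[C@@H]1OC(C)(C)O[C@H]1CC=C | intermediate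
5 | methyl (4R,5S)-2,2-dimethyl-5-[(1,2,4-trioxolan-3-yl)methyl]-1,3-dioxolane-4-carboxylate (secondary ozonide, epimers at the trioxolane carbon) | COC(=O)[C@@H]1OC(C)(C)O[C@H]1CC2OCOO2 | intermediate (not isolated)
6 | methyl (4R,5S)-2,2-dimethyl-5-(2-oxoethyl)-1,3-dioxolane-4-carboxylate | COC(=O)[C@@H]1OC(C)(C)O[C@H]1CC=O | intermediate
7 | methyl (4R,5S)-5-[(2S)-2-hydroxybut-3-en-1-yl]-2,2-dimethyl-1,3-dioxolane-4-carboxylate | COC(=O)[C@@H]1OC(C)(C)O[C@H]1C[C@H](O)C=C | intermediate
8 | methyl (4R,5S)-5-[(2S)-2-(tert-butyldimethylsilyloxy)but-3-en-1-yl]-2,2-dimethyl-1,3-dioxolane-4-carboxylate | COC(=O)[C@@H]1OC(C)(C)O[C@H]1C[C@H](O[Si](C)(C)C(C)(C)C)C=C | intermediate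
9 | (4R,5S)-5-[(2S)-2-(tert-butyldimethylsilyloxy)but-3-en-1-yl]-N-methoxy-N,2,2-trimethyl-1,3-dioxolane-4-carboxamide | CON(C)C(=O)[C@@H]1OC(C)(C)O[C@H]1C[C@H](O[Si](C)(C)C(C)(C)C)C=C | intermediate
10 | methacrolein (2-methylprop-2-enal) | CC(=C)C=O | starting material
11 | ethynylmagnesium bromide | C#C[Mg]Br | starting material
12 | (±)-2-methylpent-1-en-4-yn-3-ol | CC(=C)C(O)C#C | intermediate
13 | 1-[(4R,5S)-5-[(2S)-2-(tert-butyldimethylsilyloxy)but-3-en-1-yl]-2,2-dimethyl-1,3-dioxolan-4-yl]-4-hydroxy-5-methylhex-5-en-2-yn-1-one (both C3 epimers) | C=C(C)C(O)C#CC(=O)[C@@H]1OC(C)(C)O[C@H]1C[C@H](O[Si](C)(C)C(C)(C)C)C=C | intermediate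
14 | (2S)-2-[(4R,5S)-5-[(2S)-2-(tert-butyldimethylsilyloxy)but-3-en-1-yl]-2,2-dimethyl-1,3-dioxolan-4-yl]-6-methylhept-6-en-3-yne-2,5-diol (both C3 epimers) | C=C(C)C(O)C#C[C@](C)(O)[C@@H]1OC(C)(C)O[C@H]1C[C@H](O[Si](C)(C)C(C)(C)C)C=C | intermediate
15 | (6S)-6-[(4R,5S)-5-[(2S)-2-(tert-butyldimethylsilyloxy)but-3-en-1-yl]-2,2-dimethyl-1,3-dioxolan-4-yl]-6-hydroxy-2-methylhept-1-en-4-yn-3-one | C=C(C)C(=O)C#C[C@](C)(O)[C@@H]1OC(C)(C)O[C@H]1C[C@H](O[Si](C)(C)C(C)(C)C)C=C | intermediate
16 | (6S)-6-[(4R,5S)-5-[(2S)-2-(tert-butyldimethylsilyloxy)but-3-en-1-yl]-2,2-dimethyl-1,3-dioxolan-4-yl]-5-(diethylamino)-6-hydroxy-2-methylhepta-1,4-dien-3-one (enaminone) | C=C(C)C(=O)C=C(N(CC)CC)[C@](C)(O)[C@@H]1OC(C)(C)O[C@H]1C[C@H](O[Si](C)(C)C(C)(C)C)C=C | intermediate (not isolated)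
17 | (2R)-2-[(4R,5S)-5-[(2S)-2-(tert-butyldimethylsilyloxy)but-3-en-1-yl]-2,2-dimethyl-1,3-dioxolan-4-yl]-2-methyl-5-(prop-1-en-2-yl)furan-3(2H)-one | C=C(C)C1=CC(=O)[C@](C)(O1)[C@@H]2OC(C)(C)O[C@H]2C[C@H](O[Si](C)(C)C(C)(C)C)C=C | intermediate
18 | (2R)-2-[(4R,5S)-5-[(2S)-2-hydroxybut-3-en-1-yl]-2,2-dimethyl-1,3-dioxolan-4-yl]-2-methyl-5-(prop-1-en-2-yl)furan-3(2H)-one | C=C(C)C1=CC(=O)[C@](C)(O1)[C@@H]2OC(C)(C)O[C@H]2C[C@H](O)C=C | intermediate
19 | 2-(diethoxyphosphoryl)acetic acid | OC(=O)CP(=O)(OCC)OCC | starting material
20 | (2S)-1-[(4S,5R)-2,2-dimethyl-5-[(2R)-2-methyl-3-oxo-5-(prop-1-en-2-yl)-2,3-dihydrofuran-2-yl]-1,3-dioxolan-4-yl]but-3-en-2-yl 2-(diethoxyphosphoryl)acetate | C=C(C)C1=CC(=O)[C@](C)(O1)[C@@H]2OC(C)(C)O[C@H]2C[C@H](OC(=O)CP(=O)(OCC)OCC)C=C | intermediate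
21 | (4Z,6S,8S,9R,10R)-8,9-O-isopropylidene-8,9-dihydroxy-1-oxo-3,10-epoxy-11,12,13-trinorgermacra-2,4-dien-6-yl 2-(diethoxyphosphoryl)acetate | CCOP(=O)(OCC)CC(=O)O[C@@H]1/C=C(/C)C2=CC(=O)[C@](C)(O2)[C@@H]3OC(C)(C)O[C@H]3C1 | intermediate
22 | (4Z,6S,8S,9R,10R)-8,9-dihydroxy-1-oxo-3,10-epoxy-11,12,13-trinorgermacra-2,4-dien-6-yl 2-(diethoxyphosphoryl)acetate | CCOP(=O)(OCC)CC(=O)O[C@@H]1/C=C(/C)C2=CC(=O)[C@](C)(O2)[C@H](O)[C@@H](O)C1 | intermediate
23 | (4Z,6S,8S,9R,10R)-6-[2-(diethoxyphosphoryl)acetoxy]-9-hydroxy-1-oxo-3,10-epoxy-11,12,13-trinorgermacra-2,4-dien-8-yl 3-methylbutanoate | CCOP(=O)(OCC)CC(=O)O[C@@H]1/C=C(/C)C2=CC(=O)[C@](C)(O2)[C@H](O)[C@@H](OC(=O)CC(C)C)C1 | intermediate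
24 | (4Z,6S,8S,9R,10R)-9-acetoxy-6-[2-(diethoxyphosphoryl)acetoxy]-1-oxo-3,10-epoxy-11,12,13-trinorgermacra-2,4-dien-8-yl 3-methylbutanoate | CCOP(=O)(OCC)CC(=O)O[C@@H]1/C=C(/C)C2=CC(=O)[C@](C)(O2)[C@H](OC(C)=O)[C@@H](OC(=O)CC(C)C)C1 | intermediate
25 | (4Z,6S,8S,9R,10R)-9-acetoxy-6-[2-diazo-2-(diethoxyphosphoryl)acetoxy]-1-oxo-3,10-epoxy-11,12,13-trinorgermacra-2,4-dien-8-yl 3-methylbutanoate (key-step precursor) | CCOP(=O)(OCC)C(=[N+]=[N-])C(=O)O[C@@H]1/C=C(/C)C2=CC(=O)[C@](C)(O2)[C@H](OC(C)=O)[C@@H](OC(=O)CC(C)C)C1 | intermediate
26 | (4Z,6R,7S,8S,9R,10R)-9-acetoxy-11-(diethoxyphosphoryl)-1-oxo-3,10-epoxy-13-norgermacra-2,4-dien-12,6-olid-8-yl 3-methylbutanoate (key-step product, C11 epimers) | CCOP(=O)(OCC)C1C(=O)O[C@@H]2/C=C(/C)C3=CC(=O)[C@](C)(O3)[C@H](OC(C)=O)[C@@H](OC(=O)CC(C)C)[C@@H]12 | intermediate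
27 | (4Z,6R,7S,8S,9R,10R)-9-acetoxy-1-oxo-3,10-epoxygermacra-2,4,11(13)-trien-12,6-olid-8-yl 3-methylbutanoate (CNP0255553.1) | C=C1C(=O)O[C@@H]2/C=C(/C)C3=CC(=O)[C@](C)(O3)[C@H](OC(C)=O)[C@@H](OC(=O)CC(C)C)[C@@H]12 | target

## Step count and least certain steps

Total: 21 steps. Longest linear sequence: 20 steps (steps 1–7 and 9–21); step 8 makes the side fragment 12.

**Step 20 (key step).**
- What may go wrong: the carbenoid may be diverted into addition across the allylic C4=C5 bond or into dimerization. The C7–H bonds are inductively deactivated by oxygen on both neighbouring carbons, and the ester of a secondary alcohol must first rotate into its less favoured s-cis form. A second possibility is loss of stereocontrol by insertion into the other C7–H (cis fusion) if the ring populates a conformer with C5–C6–C7–C8 gauche.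
- Fallback: move the tether to O8, from which the same C7–H is cis (the preferred fusion for carbenoid insertion) and the olefin is remote. It sets out from 17 and comes back at 26.
  - Ring-closing metathesis of 17 under the conditions of step 15 should give the 6-O-silyl ether of the acetonide-protected bicyclic core F1.
  - Aqueous trifluoroacetic acid should give the 6-O-silyl 8,9-diol F2.
  - Carbodiimide coupling with 19 at the less hindered O8 should give the 8-O-phosphonoacetate F3.
  - Acetylation should give the 9-O-acetyl 8-O-phosphonoacetate F4.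
  - Diazo transfer as in step 19 should give the 8-O-diazophosphonoacetate F5.
  - Rh2(OAc)4 should give the cis-fused 12,8-olide phosphonate F6 by 1,5-insertion; the other 1,5 position, C9–H, is deactivated by its acetoxy group.
  - HF·pyridine should free the 6-hydroxy 12,8-olide F7.
  - Mild acid-catalysed translactonization (camphorsulfonic acid, CH2Cl2) should move the lactone to O6 and give the 8-hydroxy 12,6-olide phosphonate F8.
  - Acylation with 3-methylbutanoic anhydride and DMAP should give 26.

**Step 15 (ring-closing metathesis).**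
- What may go wrong: oligomerization by cross metathesis at the monosubstituted olefin, or no turnover at the 1,1-disubstituted olefin, which is hindered and electron-poor through conjugation with the furanone; the strain of the bridged ring adds to this.
- Fallback: close the carbocycle before the furanone exists, while the C4 olefin is still an electron-rich allylic carbinol. It sets out from 14 and comes back at 21.
  - Metathesis of 14 should give the ten-membered enyne diol F9; the alkyne, flanked by a quaternary and a branched carbinol carbon, is expected to stay out of the metathesis.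
  - MnO2 should give the cyclic hydroxy ynone F10.
  - Diethylamine, then aqueous acetic acid, should close the furanone across the ring and give the silyl ether F1.
  - HF·pyridine should give the bicyclic core alcohol F11.
  - Carbodiimide coupling with 19 should give 21.

**Step 5 (enantioselective vinylation).**
- What may go wrong: poor facial selectivity, because the dioxolane oxygens and the ester can bind zinc and open a ligand-free pathway; slow addition to an enolizable aldehyde may also allow aldol side reactions.
- Fallback: uncontrolled addition followed by stereochemical correction. It sets out from 6 and comes back at 7.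
  - Vinylmagnesium bromide in THF at −78 °C should give 7 together with its C6 epimer F12; the two diastereomers are separated.
  - F12 is inverted by a Mitsunobu reaction with 4-nitrobenzoic acid to the (6S) 4-nitrobenzoate F13.
  - Methanolysis (K2CO3, MeOH, 0 °C) should give 7.

**Step 10 (methyl addition at C10).**
- What may go wrong: erosion of chelation control, because a dioxolane oxygen is a weaker donor to magnesium than a simple ether, so that non-chelated Felkin–Anh attack gives the C10 epimer; enolization at C9 is a second risk.
- Fallback: reverse the order of the two additions, so that the opposite model delivers the same configuration. It sets out from 9 and comes back at 14.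
  - Methylmagnesium bromide on 9 should give the methyl ketone F14.
  - The dilithio derivative of 12 is then added in THF at −78 °C, a non-chelating medium in which Felkin–Anh control should apply, to give 14.

**Step 17 (site-selective acylation of O8).**
- What may go wrong: incomplete discrimination between the two secondary hydroxyls, or acyl migration between O8 and O9 under nucleophilic catalysis.
- Fallback: differentiate the diol by silylation, which is more sensitive to hindrance and not reversible. It sets out from 22 and comes back at 24.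
  - Triethylsilyl chloride and imidazole at −20 °C should give the 8-O-triethylsilyl ether F15.
  - Acetylation should give the 9-O-acetyl 8-O-silyl ether F16.
  - HF·pyridine should give the 9-O-acetyl 8-ol F17.
  - Acylation with 3-methylbutanoic anhydride and DMAP should give 24.

## Further compounds

F1 | step 20 | 6-O-(tert-butyldimethylsilyl) ether of the acetonide-protected bicyclic core (4Z,6S,8S,9R,10R) | CC(C)(C)[Si](C)(C)O[C@@H]1/C=C(/C)C2=CC(=O)[C@](C)(O2)[C@@H]3OC(C)(C)O[C@H]3C1
F2 | step 20 | 6-O-(tert-butyldimethylsilyl) 8,9-diol of the bicyclic core | CC(C)(C)[Si](C)(C)O[C@@H]1/C=C(/C)C2=CC(=O)[C@](C)(O2)[C@H](O)[C@@H](O)C1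
F3 | step 20 | 8-O-(diethylphosphonoacetyl) 6-O-silyl 9-ol | CC(C)(C)[Si](C)(C)O[C@@H]1/C=C(/C)C2=CC(=O)[C@](C)(O2)[C@H](O)[C@@H](OC(=O)CP(=O)(OCC)OCC)C1
F4 | step 20 | 9-O-acetyl 8-O-(diethylphosphonoacetyl) 6-O-silyl ether | CC(C)(C)[Si](C)(C)O[C@@H]1/C=C(/C)C2=CC(=O)[C@](C)(O2)[C@H](OC(C)=O)[C@@H](OC(=O)CP(=O)(OCC)OCC)C1
F5 | step 20 | 9-O-acetyl 8-O-[diazo(diethoxyphosphoryl)acetyl] 6-O-silyl ether | CC(C)(C)[Si](C)(C)O[C@@H]1/C=C(/C)C2=CC(=O)[C@](C)(O2)[C@H](OC(C)=O)[C@@H](OC(=O)C(=[N+]=[N-])P(=O)(OCC)OCC)C1
F6 | step 20 | cis-fused 12,8-olide 11-phosphonate with 9-O-acetyl and 6-O-silyl groups (C11 epimers) | CC(C)(C)[Si](C)(C)O[C@@H]1/C=C(/C)C2=CC(=O)[C@](C)(O2)[C@H](OC(C)=O)[C@H]3OC(=O)C(P(=O)(OCC)OCC)[C@H]31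
F7 | step 20 | 6-hydroxy 12,8-olide 11-phosphonate with 9-O-acetyl group | O[C@@H]1/C=C(/C)C2=CC(=O)[C@](C)(O2)[C@H](OC(C)=O)[C@H]3OC(=O)C(P(=O)(OCC)OCC)[C@H]31
F8 | step 20 | 8-hydroxy 12,6-olide 11-phosphonate with 9-O-acetyl group (26 without the isovalerate) | CCOP(=O)(OCC)C1C(=O)O[C@@H]2/C=C(/C)C3=CC(=O)[C@](C)(O3)[C@H](OC(C)=O)[C@@H](O)[C@@H]12
F9 | step 15 | ten-membered enyne diol from metathesis of 14 (6-O-silyl, 8,9-O-isopropylidene, C3 epimers) | CC(C)(C)[Si](C)(C)O[C@@H]1/C=C(/C)C(O)C#C[C@](C)(O)[C@@H]2OC(C)(C)O[C@H]2C1
F10 | step 15 | ten-membered 10-hydroxy ynone (C3 ketone) | CC(C)(C)[Si](C)(C)O[C@@H]1/C=C(/C)C(=O)C#C[C@](C)(O)[C@@H]2OC(C)(C)O[C@H]2C1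
F11 | step 15 | acetonide-protected bicyclic core alcohol (6-OH) | O[C@@H]1/C=C(/C)C2=CC(=O)[C@](C)(O2)[C@@H]3OC(C)(C)O[C@H]3C1
F12 | step 5 | methyl (4R,5S)-5-[(2R)-2-hydroxybut-3-en-1-yl]-2,2-dimethyl-1,3-dioxolane-4-carboxylate (C6 epimer of 7) | COC(=O)[C@@H]1OC(C)(C)O[C@H]1C[C@@H](O)C=C
F13 | step 5 | (6S) 4-nitrobenzoate of 7 | COC(=O)[C@@H]1OC(C)(C)O[C@H]1C[C@H](OC(=O)c2ccc(cc2)[N+](=O)[O-])C=C
F14 | step 10 | 1-[(4R,5S)-5-[(2S)-2-(tert-butyldimethylsilyloxy)but-3-en-1-yl]-2,2-dimethyl-1,3-dioxolan-4-yl]ethan-1-one | CC(=O)[C@@H]1OC(C)(C)O[C@H]1C[C@H](O[Si](C)(C)C(C)(C)C)C=C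
F15 | step 17 | 8-O-triethylsilyl ether of 22 | CCOP(=O)(OCC)CC(=O)O[C@@H]1/C=C(/C)C2=CC(=O)[C@](C)(O2)[C@H](O)[C@@H](O[Si](CC)(CC)CC)C1
F16 | step 17 | 9-O-acetyl 8-O-triethylsilyl derivative of 22 | CCOP(=O)(OCC)CC(=O)O[C@@H]1/C=C(/C)C2=CC(=O)[C@](C)(O2)[C@H](OC(C)=O)[C@@H](O[Si](CC)(CC)CC)C1
F17 | step 17 | 9-O-acetyl derivative of 22 with free 8-OH | CCOP(=O)(OCC)CC(=O)O[C@@H]1/C=C(/C)C2=CC(=O)[C@](C)(O2)[C@H](OC(C)=O)[C@@H](O)C1
A1 | alternative 1 | ten-membered 1-ethoxy enone from the oxy-Cope shift (C10 set, trans C8=C9, three methoxymethyl ethers) | COCO[C@@H]1/C=C(/C)C(=O)/C=C(OCC)\[C@](C)(OCOC)/C=C/[C@H]1C(COCOC)=C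
A2 | alternative 2 | furanone-bridged ten-membered C6 ketone acid with 8,9-bis(silyl ether) | C[C@@H]1CC(=O)[C@H](CC(=O)O)[C@H](O[Si](C)(C)C(C)(C)C)[C@@H](O[Si](C)(C)C(C)(C)C)[C@@]2(C)OC1=CC2=O
A3 | alternative 3 | bicyclic α-methylene lactone core with free C9 hydroxyl and C8 p-methoxybenzyl ether | C=C1C(=O)O[C@@H]2/C=C(/C)C3=CC(=O)[C@](C)(O3)[C@H](O)[C@@H](OCc4ccc(OC)cc4)[C@@H]12
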